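Micromolar is the unit to count this flask in: c(impurity) of 0.26 µM stands beside c(enzyme) of 2.0 µM.

common to all: starting material 20 mM; impurity 0.26 µM
- dawn: second substrate 40 mM; enzyme 1 µM; run made earlier
- dusk: second substrate 40 mM; enzyme 1.5 µM; run made earlier
- flask: second substrate 40.0 mM; enzyme 2.0 µM

| run | time / h | target / % | starting material / % |
|---|---|---|---|
| dawn | 2.50 | 6.7 | 92.2 |
| dawn | 4.00 | 10.9 | 89.3 |
| dawn | 6.00 | 15.8 | 84.3 |
| dawn | 8.00 | 20.0 | 79.5 |
| dawn | 12.0 | 28.9 | 71.7 |
| dawn | 20.0 | 42.9 | 55.9 |
| dawn | 30.0 | 57.5 | 40.9 |
| dusk | 4.00 | 17.1 | 83.1 |
| dusk | 8.00 | 32.0 | 67.7 |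
| dusk | 12.0 | 44.4 | 56.6 |
| dusk | 15.0 | 51.2 | 48.2 |
| dusk | 20.0 | 62.4 | 37.2 |
| dusk | 25.0 | 71.9 | 28.5 |
| dusk | 30.0 | 77.8 | 20.9 |

(scatter of a reading: 0.5 percentage points)

- apparent order in enzyme when 50% of the starting material are converted (percent change of the rate of making target for one percent more enzyme charged)
- factor on the rate of making target when 50% of the starting material are converted if second substrate is charged twice over

- no earlier run changes the charge of second substrate; that part of a forecast is a guess

1. Take the rate as proportional to the enzyme that impurity has not taken, one impurity per enzyme. At one end, with c(impurity) nil, the order in enzyme is one. At the other, with c(impurity) equal to c(enzyme), no enzyme is free to work. Joining the ends gives 1.74 µM for the flask: the working enzyme, c(enzyme) minus c(impurity). The order is then c(enzyme) over working enzyme.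

2. By this rule, the opposite outcome, an order far above one, asks for c(impurity) close to c(enzyme). This flask's impurity is 13.0% of its enzyme, so my reckoning gives an order of 1.15.

3. The readings can test the rule. At 8.00 h, ln(1 − target) in the dusk run over that in the dawn run reads 1.73. That is more than the enzyme ratio of 1.50, and the working-enzyme ratio is 1.68.

4. The forecast gives 1.15 for the order and 1.2 for the doubling factor, the latter “weakly supported”. No earlier run varies second substrate, and working enzyme is silent on it.

5. The flask gives an order of 1.1 and a doubling factor of 2.05, against the forecast's 1.2.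

    starting material + enzyme ⇌ starting complex (K = 75.0 M⁻¹, k = 950 M⁻¹ s⁻¹)
    second substrate + starting complex ⇌ ternary complex (K = 8.24 M⁻¹, k = 233 M⁻¹ s⁻¹)
    ternary complex → enzyme + target (k = 1.26 s⁻¹)
    enzyme + impurity → spent catalyst (k = 991 M⁻¹ s⁻¹)

The two part on second substrate. In this flask at 50% conversion, its apparent order stands at 1.2, in part through the reverse step of ternary complex to second substrate + starting complex: the same flask without that step shows an order of 0.39, and a rate 7.24 times the actual one. For enzyme, c(enzyme) over working enzyme in this flask is 1.15, beside the order of 1.1. With twice the enzyme, working enzyme rises to 3.74 µM, which puts the time to that conversion at 0.465 of the flask's; the simulated factor is 0.467.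

The earlier runs and the new flask come from a simulation for an exercise, and the scatter is random.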